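**Strategy**

Every ring carbon of the target cyclohexane bears oxygen, and the tertiary oxygen on C1 (the carbon carrying C7) is cis to the secondary oxygen on C2, both lying opposite the oxygen on C3. The route rests on cutting C1–C2: a SmI2 pinacol cyclisation of an acyclic keto-aldehyde closes the six-membered ring and sets C1 and C2 in one operation. The precursor has the ketone at C1, flanked by C7H2OBn and an acetonide across C6/C5, a silyl ether at C4, a benzyl ether at C3 and the aldehyde at C2; its four stereocentres come intact from D-gulono-1,4-lactone. Esterification and a cyclic-sulfate ring closure finish the oxirane.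

Key step: step 11

Remark: ring atoms are numbered C1 (quaternary oxirane carbon bearing C7), C2 and C3 (acetoxy carbons), C4 and C5 (carbinols), C6 (oxirane CH); the face of C7, O3 and O5 is called upper, the face of the oxirane oxygen, O2 and O4 lower. Compounds 1–7 keep D-gulonic numbering, whose C1, C2, C3, C4, C5, C6 become ring C1, C6, C5, C4, C3, C2. Tributyl(iodomethyl)stannane is taken to be a purchasable reagent.

**Route**

Step 1
Reactants: 1 D-gulono-1,4-lactone
Product: 2 2,3:5,6-di-O-isopropylidene-D-gulono-1,4-lactone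
Conditions: 2,2-dimethoxypropane, acetone, TsOH·H2O (cat.), rt
Reagents that add atoms: 2,2-dimethoxypropane, COC(C)(C)OC
Why: Acid-catalysed acetal exchange (isopropylidenation) turns the cis-2,3-diol on the lactone ring and the terminal 5,6-diol into dioxolanes without touching a stereocentre.

Step 2
Reactants: 2 2,3:5,6-di-O-isopropylidene-D-gulono-1,4-lactone
Product: 3 2,3-O-isopropylidene-D-gulono-1,4-lactone
Conditions: AcOH/H2O (7:3), rt
Reagents that add atoms: none
Why: Selective acetal hydrolysis, since the terminal dioxolane is cleaved by dilute acid well before the ring-fused 2,3-acetonide, which is deactivated by the neighbouring lactone carbonyl.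

Step 3
Reactants: 3 2,3-O-isopropylidene-D-gulono-1,4-lactone
Product: 4 6-O-(tert-butyldimethylsilyl)-2,3-O-isopropylidene-D-gulono-1,4-lactone
Conditions: TBSCl (1.05 equiv), imidazole, DMF, 0 °C
Reagents that add atoms: tert-butyldimethylsilyl chloride, CC(C)(C)[Si](C)(C)Cl
Why: Chemoselective silylation, the primary 6-hydroxyl reacting much faster with the bulky silyl chloride than the secondary 5-hydroxyl.

Step 4
Reactants: 4 6-O-(tert-butyldimethylsilyl)-2,3-O-isopropylidene-D-gulono-1,4-lactone
Product: 5 5-O-benzyl-6-O-(tert-butyldimethylsilyl)-2,3-O-isopropylidene-D-gulono-1,4-lactone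
Conditions: BnOC(=NH)CCl3, TfOH (cat.), CH2Cl2/cyclohexane, 0 °C to rt
Reagents that add atoms: benzyl 2,2,2-trichloroacetimidate, ClC(Cl)(Cl)C(=N)OCc1ccccc1
Why: Acid-catalysed trichloroacetimidate benzylation etherifies the only free hydroxyl without base, so the lactone is neither opened nor epimerised at its α-carbon.

Step 5
Reactants: 5 5-O-benzyl-6-O-(tert-butyldimethylsilyl)-2,3-O-isopropylidene-D-gulono-1,4-lactone
Product: 6 5-O-benzyl-6-O-(tert-butyldimethylsilyl)-2,3-O-isopropylidene-N-methoxy-N-methyl-D-gulonamide (4-hydroxyl free)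
Conditions: MeNH(OMe)·HCl, AlMe3, CH2Cl2, 0 °C to rt; aq. potassium sodium tartrate (KNaC4H4O6)
Reagents that add atoms: N,O-dimethylhydroxylamine hydrochloride, Cl.CNOC
Why: Weinreb aminolysis of a lactone, in which the aluminium amide attacks the acyl carbon and frees only the 4-hydroxyl, leaving all stereocentres unchanged.

Step 6
Reactants: 6 5-O-benzyl-6-O-(tert-butyldimethylsilyl)-2,3-O-isopropylidene-N-methoxy-N-methyl-D-gulonamide
Product: 7 5-O-benzyl-4,6-bis-O-(tert-butyldimethylsilyl)-2,3-O-isopropylidene-N-methoxy-N-methyl-D-gulonamide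
Conditions: TBSOTf, 2,6-lutidine, CH2Cl2, −78 to 0 °C (crude 6 used at once)
Reagents that add atoms: tert-butyldimethylsilyl trifluoromethanesulfonate, CC(C)(C)[Si](C)(C)OS(=O)(=O)C(F)(F)F
Why: Silylation with a silyl triflate is fast enough at low temperature to cap the hindered 4-hydroxyl before it can close back to the lactone.

Step 7
Reactants: 8 benzyl alcohol; 9 tributyl(iodomethyl)stannane
Product: 11 tributyl[(benzyloxy)methyl]stannane, via sodium benzyloxide 10 (not isolated)
Conditions: NaH, THF/DMF, 0 °C; then 9, rt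
Reagents that add atoms: none
Why: Williamson ether synthesis, the alkoxide displacing iodide from the primary iodomethyl carbon by SN2.

Step 8
Reactants: 7 5-O-benzyl-4,6-bis-O-(tert-butyldimethylsilyl)-2,3-O-isopropylidene-N-methoxy-N-methyl-D-gulonamide; 11 tributyl[(benzyloxy)methyl]stannane
Product: 13 1,6-di-O-benzyl-5,7-bis-O-(tert-butyldimethylsilyl)-3,4-O-isopropylidene-keto-D-gulo-hept-2-ulose, via (benzyloxymethyl)lithium 12 (not isolated)
Conditions: 11, n-BuLi, THF, −78 °C; then 7, −78 °C; aq. NH4Cl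
Reagents that add atoms: none
Why: Weinreb ketone synthesis after tin–lithium exchange; lithium chelation by the N-methoxy group holds the adduct until quench, so no second addition occurs and the α-stereocentre is not epimerised at −78 °C.

Step 9
Reactants: 13 1,6-di-O-benzyl-5,7-bis-O-(tert-butyldimethylsilyl)-3,4-O-isopropylidene-keto-D-gulo-hept-2-ulose
Product: 14 1,6-di-O-benzyl-5-O-(tert-butyldimethylsilyl)-3,4-O-isopropylidene-keto-D-gulo-hept-2-ulose (primary hydroxyl at ring C2 free)
Conditions: HF·pyridine, pyridine, THF, 0 °C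
Reagents that add atoms: none
Why: Selective desilylation, the unhindered primary silyl ether being cleaved well before the secondary one flanked by two branched carbons, in a weakly acidic medium that does not epimerise the cis-dioxolane ketone.

Step 10
Reactants: 14 1,6-di-O-benzyl-5-O-(tert-butyldimethylsilyl)-3,4-O-isopropylidene-keto-D-gulo-hept-2-ulose
Product: 15 2,7-di-O-benzyl-3-O-(tert-butyldimethylsilyl)-4,5-O-isopropylidene-L-gluco-heptos-6-ulose (acyclic keto-aldehyde; ring numbering C2 aldehyde and C1 ketone)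
Conditions: Dess–Martin periodinane, CH2Cl2, 0 °C to rt; crude 15 used at once
Reagents that add atoms: none
Why: Dess–Martin oxidation converts the primary alcohol into the aldehyde under non-enolising conditions that leave the ketone and the α-benzyloxy stereocentre intact.

Step 11
Reactants: 15 2,7-di-O-benzyl-3-O-(tert-butyldimethylsilyl)-4,5-O-isopropylidene-L-gluco-heptos-6-ulose
Product: 16 3-O-benzyl-1-C-(benzyloxymethyl)-4-O-(tert-butyldimethylsilyl)-5,6-O-isopropylidene-cyclohexane-1,2,3,4,5,6-hexol (1,2-cis-diol; O1/O2/O4 lower face; C7/O3/O5/O6 upper face)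
Conditions: 15 added slowly to SmI2 (3 equiv), t-BuOH (3 equiv), THF, −78 to −30 °C; aq. NaHCO3
Reagents that add atoms: none
Why: Divalent samarium transfers one electron to the C2 aldehyde, the ketyl held on trivalent samarium adds to the samarium-coordinated C1 ketone, and a second electron followed by protonation from t-BuOH releases the diol; the closest known reaction type is the SmI2 pinacol carbocyclisation of sugar-derived 1,6-dicarbonyl compounds to inositols and C-branched cyclitols. The cyclohexane closes in a 6-exo-trig mode through the new C1–C2 bond. Both oxygens stay bound to samarium while the bond forms, which sets C1 and C2 as a cis-diol. The face is fixed by the neighbouring centres: the C–O bonds at C6 (acetonide oxygen) and C3 (benzyloxy) both point to the upper face and the metal-bound oxygens avoid them, so O1 and O2 should form on the lower face in a chair-like transition state with the C3, C4 and C5 substituents equatorial, the two directing groups reinforcing each other. The step needs ring closure to outrun simple carbonyl reduction, intermolecular coupling and reductive cleavage of the C–O bonds next to the ketone, which low temperature, slow addition to excess SmI2, the absence of HMPA and the cis-fused acetonide that holds the two chain ends close should secure.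

Step 12
Reactants: 16 3-O-benzyl-1-C-(benzyloxymethyl)-4-O-(tert-butyldimethylsilyl)-5,6-O-isopropylidene-cyclohexane-1,2,3,4,5,6-hexol
Product: 17 4-O-(tert-butyldimethylsilyl)-1-C-(hydroxymethyl)-5,6-O-isopropylidene-cyclohexane-1,2,3,4,5,6-hexol (O1/O2/O3/O7 free)
Conditions: H2 (1 atm), Pd(OH)2/C, EtOAc, rt
Reagents that add atoms: none
Why: Catalytic hydrogenolysis cleaves both benzyl ethers while the silyl ether, the acetonide and all stereocentres are inert to hydrogen.

Step 13
Reactants: 17 4-O-(tert-butyldimethylsilyl)-1-C-(hydroxymethyl)-5,6-O-isopropylidene-cyclohexane-1,2,3,4,5,6-hexol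
Product: 18 1-C-(benzoyloxymethyl)-4-O-(tert-butyldimethylsilyl)-5,6-O-isopropylidene-cyclohexane-1,2,3,4,5,6-hexol (O1/O2/O3 free)
Conditions: BzCl (1.05 equiv), 2,4,6-collidine, CH2Cl2, −40 to 0 °C
Reagents that add atoms: benzoyl chloride, O=C(Cl)c1ccccc1
Why: Regioselective acylation, because at low temperature with a hindered pyridine base the acid chloride should take the primary C7 hydroxyl in preference to the doubly flanked secondary hydroxyls and the tertiary one.

Step 14
Reactants: 18 1-C-(benzoyloxymethyl)-4-O-(tert-butyldimethylsilyl)-5,6-O-isopropylidene-cyclohexane-1,2,3,4,5,6-hexol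
Product: 19 2,3-di-O-acetyl-1-C-(benzoyloxymethyl)-4-O-(tert-butyldimethylsilyl)-5,6-O-isopropylidene-cyclohexane-1,2,3,4,5,6-hexol (O1 free)
Conditions: Ac2O, pyridine, DMAP (cat.), CH2Cl2, 0 °C to rt
Reagents that add atoms: acetic anhydride, CC(=O)OC(C)=O
Why: Standard esterification acetylates the secondary hydroxyls at C2 and C3, whereas the tertiary C1 hydroxyl is too hindered to react under these mild conditions.

Step 15
Reactants: 19 2,3-di-O-acetyl-1-C-(benzoyloxymethyl)-4-O-(tert-butyldimethylsilyl)-5,6-O-isopropylidene-cyclohexane-1,2,3,4,5,6-hexol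
Product: 20 2,3-di-O-acetyl-1-C-(benzoyloxymethyl)-4-O-(tert-butyldimethylsilyl)-cyclohexane-1,2,3,4,5,6-hexol (O1/O5/O6 free)
Conditions: AcOH/H2O (4:1), 50 °C
Reagents that add atoms: none
Why: Acid-catalysed acetal hydrolysis removes the cis-fused isopropylidene group under conditions mild enough for the hindered secondary silyl ether and the three esters.

Step 16
Reactants: 20 2,3-di-O-acetyl-1-C-(benzoyloxymethyl)-4-O-(tert-butyldimethylsilyl)-cyclohexane-1,2,3,4,5,6-hexol
Product: 22 5,6-cyclic sulfate of 20 (C1 hydroxyl free), via 5,6-cyclic sulfite 21 (not isolated)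
Conditions: SOCl2, Et3N, CH2Cl2, 0 °C; then RuCl3·3H2O (cat.), NaIO4, MeCN/EtOAc/H2O, 0 °C
Reagents that add atoms: thionyl chloride, O=S(Cl)Cl; sodium periodate, [Na+].[O-]I(=O)(=O)=O
Why: Cyclic sulfite formation followed by RuO4-catalysed oxidation at sulfur; only the cis-5,6-diol can bridge through sulfur, since the C1 hydroxyl is tertiary and anti to O6, and no carbon stereocentre is involved.

Step 17
Reactants: 22 5,6-cyclic sulfate of 20
Product: 24 2,3-di-O-acetyl-7-O-benzoyl-4-O-(tert-butyldimethylsilyl) 1,6-epoxide (oxirane oxygen on the lower face; O5 free), via epoxide 5-O-sulfate sodium salt 23 (not isolated)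
Conditions: NaH (1.1 equiv), THF, 0 °C; then H2SO4 (0.3 equiv), H2O (2 equiv), THF, rt
Reagents that add atoms: none
Why: Intramolecular SN2 opening of a cyclic sulfate by a neighbouring alkoxide (3-exo-tet epoxide closure): in the chair with all other ring substituents equatorial the axial C1 alkoxide is antiperiplanar to the axial C6–O bond, so it displaces the sulfate oxygen with inversion at C6 and places the oxirane on the lower face, after which the C5 sulfate half-ester is hydrolysed by catalytic acid with S–O cleavage and retention at C5.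

Step 18
Reactants: 24 2,3-di-O-acetyl-7-O-benzoyl-4-O-(tert-butyldimethylsilyl) 1,6-epoxide
Product: 25 target CNP0171674.1
Conditions: HF·pyridine, pyridine, THF, 0 °C to rt
Reagents that add atoms: none
Why: Fluoride-mediated desilylation in a buffered, weakly acidic medium frees O4 without the base-promoted acetyl or epoxide migration that an alkoxide next to the esters and the oxirane would allow.

**Compound list**

1 | D-gulono-1,4-lactone | O=C1O[C@@H]([C@H](O)CO)[C@@H](O)[C@H]1O | starting material
2 | 2,3:5,6-di-O-isopropylidene-D-gulono-1,4-lactone | O=C1O[C@@H]([C@H]2COC(C)(C)O2)[C@H]3OC(C)(C)O[C@@H]13 | intermediate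
3 | 2,3-O-isopropylidene-D-gulono-1,4-lactone | O=C1O[C@@H]([C@H](O)CO)[C@H]2OC(C)(C)O[C@@H]12 | intermediate
4 | 6-O-(tert-butyldimethylsilyl)-2,3-O-isopropylidene-D-gulono-1,4-lactone | O=C1O[C@@H]([C@H](O)CO[Si](C)(C)C(C)(C)C)[C@H]2OC(C)(C)O[C@@H]12 | intermediate
5 | 5-O-benzyl-6-O-(tert-butyldimethylsilyl)-2,3-O-isopropylidene-D-gulono-1,4-lactone | O=C1O[C@@H]([C@H](OCc3ccccc3)CO[Si](C)(C)C(C)(C)C)[C@H]2OC(C)(C)O[C@@H]12 | intermediate
6 | 5-O-benzyl-6-O-(tert-butyldimethylsilyl)-2,3-O-isopropylidene-N-methoxy-N-methyl-D-gulonamide (4-OH free) | CC(C)(C)[Si](C)(C)OC[C@@H](OCc1ccccc1)[C@H](O)[C@H]2OC(C)(C)O[C@H]2C(=O)N(C)OC | intermediate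
7 | 5-O-benzyl-4,6-bis-O-(tert-butyldimethylsilyl)-2,3-O-isopropylidene-N-methoxy-N-methyl-D-gulonamide | CC(C)(C)[Si](C)(C)OC[C@@H](OCc1ccccc1)[C@H](O[Si](C)(C)C(C)(C)C)[C@H]2OC(C)(C)O[C@H]2C(=O)N(C)OC | intermediate
8 | benzyl alcohol | OCc1ccccc1 | starting material
9 | tributyl(iodomethyl)stannane | CCCC[Sn](CCCC)(CCCC)CI | starting material
10 | sodium benzyloxide (not isolated) | [Na+].[O-]Cc1ccccc1 | intermediate
11 | tributyl[(benzyloxy)methyl]stannane | CCCC[Sn](CCCC)(CCCC)COCc1ccccc1 | intermediate
12 | (benzyloxymethyl)lithium (not isolated) | [Li]COCc1ccccc1 | intermediate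
13 | 1,6-di-O-benzyl-5,7-bis-O-(tert-butyldimethylsilyl)-3,4-O-isopropylidene-keto-D-gulo-hept-2-ulose; ring numbering C7H2OBn–C1(=O)–C6/C5 (acetonide)–C4(OTBS)–C3(OBn)–C2H2OTBS | CC(C)(C)[Si](C)(C)OC[C@@H](OCc1ccccc1)[C@H](O[Si](C)(C)C(C)(C)C)[C@H]2OC(C)(C)O[C@H]2C(=O)COCc1ccccc1 | intermediate
14 | 1,6-di-O-benzyl-5-O-(tert-butyldimethylsilyl)-3,4-O-isopropylidene-keto-D-gulo-hept-2-ulose (ring C2 primary alcohol) | OC[C@@H](OCc1ccccc1)[C@H](O[Si](C)(C)C(C)(C)C)[C@H]2OC(C)(C)O[C@H]2C(=O)COCc1ccccc1 | intermediate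
15 | 2,7-di-O-benzyl-3-O-(tert-butyldimethylsilyl)-4,5-O-isopropylidene-L-gluco-heptos-6-ulose; acyclic keto-aldehyde, ring C2 aldehyde, ring C1 ketone | O=C[C@@H](OCc1ccccc1)[C@H](O[Si](C)(C)C(C)(C)C)[C@H]2OC(C)(C)O[C@H]2C(=O)COCc1ccccc1 | intermediate
16 | 3-O-benzyl-1-C-(benzyloxymethyl)-4-O-(tert-butyldimethylsilyl)-5,6-O-isopropylidene-cyclohexane-1,2,3,4,5,6-hexol; O1, O2, O4 lower face, C7, O3, O5, O6 upper face | C(c3ccccc3)O[C@H]1[C@H](O[Si](C)(C)C(C)(C)C)[C@H]2OC(C)(C)O[C@H]2[C@@](O)(COCc2ccccc2)[C@@H]1O | intermediate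
17 | 4-O-(tert-butyldimethylsilyl)-1-C-(hydroxymethyl)-5,6-O-isopropylidene-cyclohexane-1,2,3,4,5,6-hexol, same faces as 16 | O[C@H]1[C@H](O[Si](C)(C)C(C)(C)C)[C@H]2OC(C)(C)O[C@H]2[C@@](O)(CO)[C@@H]1O | intermediate
18 | 7-O-benzoate of 17 | O[C@H]1[C@H](O[Si](C)(C)C(C)(C)C)[C@H]2OC(C)(C)O[C@H]2[C@@](O)(COC(=O)c2ccccc2)[C@@H]1O | intermediate
19 | 2,3-di-O-acetate of 18 (tertiary O1 free) | CC(=O)O[C@H]1[C@H](O[Si](C)(C)C(C)(C)C)[C@H]2OC(C)(C)O[C@H]2[C@@](O)(COC(=O)c2ccccc2)[C@@H]1OC(C)=O | intermediate
20 | 1,5,6-triol from 19 (O5 and O6 upper face, O1 lower face) | CC(=O)O[C@H]1[C@H](O[Si](C)(C)C(C)(C)C)[C@@H](O)[C@@H](O)[C@@](O)(COC(=O)c2ccccc2)[C@@H]1OC(C)=O | intermediate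
21 | 5,6-cyclic sulfite of 20, either configuration at sulfur (not isolated) | CC(=O)O[C@H]1[C@H](O[Si](C)(C)C(C)(C)C)[C@H]2OS(=O)O[C@H]2[C@@](O)(COC(=O)c2ccccc2)[C@@H]1OC(C)=O | intermediate
22 | 5,6-cyclic sulfate of 20 | CC(=O)O[C@H]1[C@H](O[Si](C)(C)C(C)(C)C)[C@H]2OS(=O)(=O)O[C@H]2[C@@](O)(COC(=O)c2ccccc2)[C@@H]1OC(C)=O | intermediate
23 | sodium 5-O-sulfate of the C1–C6 epoxide (not isolated) | CC(=O)O[C@H]1[C@H](O[Si](C)(C)C(C)(C)C)[C@@H](OS(=O)(=O)[O-])[C@@H]2O[C@]2(COC(=O)c2ccccc2)[C@@H]1OC(C)=O.[Na+] | intermediate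
24 | 4-O-(tert-butyldimethylsilyl) ether of the target | CC(=O)O[C@H]1[C@H](O[Si](C)(C)C(C)(C)C)[C@@H](O)[C@@H]2O[C@]2(COC(=O)c2ccccc2)[C@@H]1OC(C)=O | intermediate
25 | CNP0171674.1: 2,3-di-O-acetyl-7-O-benzoyl C1–C6 epoxide with free O4 and O5 | CC(=O)O[C@H]1[C@H](O)[C@@H](O)[C@@H]2O[C@]2(COC(=O)c2ccccc2)[C@@H]1OC(C)=O | target

**Step count and risks**

Total step count: 18. Longest linear sequence: 17 steps (steps 1–6 and 8–18, from 1 to 25); step 7 is a one-step side branch.

Steps most likely to fail:

1. Step 11. What may go wrong: reduction of a carbonyl without ring closure, reductive loss of an oxygen substituent next to the ketone (at C6 or C7), or insufficient facial discrimination in the coupling. Fallback, from 15 back to 16: double Wittig methylenation of both carbonyls (Ph3PCH3Br, KN(SiMe3)2, THF, −78 to 0 °C) should give the 1,7-diene F1. Ring-closing metathesis with second-generation Grubbs catalyst (CH2Cl2, 40 °C) should close the cyclohexene F2 with the C1=C2 double bond. Dihydroxylation with OsO4 (cat.) and N-methylmorpholine N-oxide in acetone/H2O should then add both hydroxyls from the lower face, opposite the two allylic oxygens on C6 and C3, and return diol 16.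

2. Step 17. What may go wrong: acyl transfer from O2 or O7 to the C1 alkoxide competing with ring closure, or acid-promoted opening of the new oxirane while the sulfate half-ester is hydrolysed. Fallback, from 20 directly to 25: selective silylation of the equatorial O5 (TESCl, imidazole, DMF, −30 °C), which is less hindered than the axial O6 next to the quaternary carbon, should give the 5-O-triethylsilyl ether F3. Tf2O and pyridine in CH2Cl2 at −20 °C should form the C6 triflate F4, which the neutral, antiperiplanar C1 hydroxyl displaces in the same flask to give the bis-silylated epoxide F5. HF·pyridine in THF then removes both silyl groups and delivers 25 without strong base or sulfate hydrolysis.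

3. Step 13. What may go wrong: insufficient discrimination between the primary C7 hydroxyl and the secondary ring hydroxyls, leading to over-benzoylation or benzoylation at O2. Fallback, from 17 back to 19: TBSCl and imidazole (DMF, 0 °C) should silylate only the primary hydroxyl to give the 7-O-silyl ether F6. Ac2O, pyridine and DMAP give its 2,3-diacetate F7. Buffered HF·pyridine (THF, 0 °C) cleaves the primary silyl ether as in step 9 to give the 7-hydroxy diacetate F8. BzCl and pyridine then benzoylate the primary hydroxyl, the only other free hydroxyl being tertiary, and return 19.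

**Further compounds**

F1 | step 11 | 1,7-diene from double methylenation of 15 | C=C[C@@H](OCc1ccccc1)[C@H](O[Si](C)(C)C(C)(C)C)[C@H]2OC(C)(C)O[C@H]2C(=C)COCc1ccccc1
F2 | step 11 | cyclohexene with C1=C2 double bond (3-O-benzyl, 4-O-TBS, 5,6-O-isopropylidene, C1 benzyloxymethyl) | C(c3ccccc3)O[C@H]1[C@H](O[Si](C)(C)C(C)(C)C)[C@H]2OC(C)(C)O[C@H]2C(COCc2ccccc2)=C1
F3 | step 17 | 5-O-triethylsilyl ether of 20 | CC(=O)O[C@H]1[C@H](O[Si](C)(C)C(C)(C)C)[C@@H](O[Si](CC)(CC)CC)[C@@H](O)[C@@](O)(COC(=O)c2ccccc2)[C@@H]1OC(C)=O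
F4 | step 17 | C6 triflate of F3 | CC(=O)O[C@H]1[C@H](O[Si](C)(C)C(C)(C)C)[C@@H](O[Si](CC)(CC)CC)[C@@H](OS(=O)(=O)C(F)(F)F)[C@@](O)(COC(=O)c2ccccc2)[C@@H]1OC(C)=O
F5 | step 17 | 4-O-TBS 5-O-TES ether of the target | CC(=O)O[C@H]1[C@H](O[Si](C)(C)C(C)(C)C)[C@@H](O[Si](CC)(CC)CC)[C@@H]2O[C@]2(COC(=O)c2ccccc2)[C@@H]1OC(C)=O
F6 | step 13 | 7-O-(tert-butyldimethylsilyl) ether of 17 | O[C@H]1[C@H](O[Si](C)(C)C(C)(C)C)[C@H]2OC(C)(C)O[C@H]2[C@@](O)(CO[Si](C)(C)C(C)(C)C)[C@@H]1O
F7 | step 13 | 2,3-di-O-acetate of F6 | CC(=O)O[C@H]1[C@H](O[Si](C)(C)C(C)(C)C)[C@H]2OC(C)(C)O[C@H]2[C@@](O)(CO[Si](C)(C)C(C)(C)C)[C@@H]1OC(C)=O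
F8 | step 13 | 7-hydroxy 2,3-di-O-acetate (O1 and O7 free) | CC(=O)O[C@H]1[C@H](O[Si](C)(C)C(C)(C)C)[C@H]2OC(C)(C)O[C@H]2[C@@](O)(CO)[C@@H]1OC(C)=O
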